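**Strategy**

The synthesis rests on disconnecting ring C (cyclopentane) between C-3a', the O–CH carbon it shares with pyran ring B, and the spiro carbon C-1 of cyclohexene ring D. The key step exploits two features: C-3a' is an aldehyde-level carbon flanked by two quaternary carbons, and C-1 is the α-carbon of a latent menthone-type ketone at C-2. A 3,3,4-trisubstituted 2-acetoxychroman whose side chain ends in a menthone-derived 2-alkylidenecyclohexanone is hydrosilylated to one silyl enol ether, which closes ring C onto the chromanyl oxocarbenium ion, setting C-3a' and the spiro centre while both acetal anomers and both enone geometries converge. The alkene is unveiled last from an enol triflate.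

Key step: step 7

**Remarks**

- Locants are those of spiro[cyclohex-2-ene-1,3'-cyclopenta[b]chromene]. Ring A is the arene, ring B the pyran, ring C the cyclopentane and ring D the cyclohexene. Chroman intermediates carry chroman locants.
- Assumption: (+)-menthone, the (2R,5S) enantiomer, is purchased; if only (+)-menthol is at hand, it would be oxidised first.
- The antipode of the ligand in step 1 is to be fixed in a pilot run so that the 4R lactone results.
- The isopropyl-bearing carbon of ring D is epimerisable up to step 8 and is made planar there, so its configuration is of no consequence.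

**Route**

Step 1
Reactants: 1 5,7-dimethoxycoumarin
Product: 2 (4R)-4-isobutyl-5,7-dimethoxychroman-2-one
Conditions: i-BuMgBr, CuBr·SMe2 (5 mol %), (R)-1-[(S)-2-(diphenylphosphino)ferrocenyl]ethyldicyclohexylphosphine or its antipode (6 mol %), t-BuOMe, −78 °C; aq. NH4Cl
Reagents that add atoms: isobutylmagnesium bromide, CC(C)C[Mg]Br
Why: Copper-catalysed asymmetric conjugate addition of a Grignard reagent to the coumarin enoate, in which the chiral ferrocenyl diphosphine–copper complex selects the face of C-4 and so sets the benzylic centre.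

Step 2
Reactants: 2 (4R)-4-isobutyl-5,7-dimethoxychroman-2-one
Product: 3 (3R,4R)-4-isobutyl-5,7-dimethoxy-3-methylchroman-2-one (trans)
Conditions: LiN(SiMe3)2, THF, −78 °C; MeI, −78 → −40 °C
Reagents that add atoms: iodomethane, CI
Why: Lactone enolate alkylation in which methyl iodide should enter anti to the C-4 isobutyl group, although this centre is enolised again in step 3 and its configuration does not matter.

Step 3
Reactants: 3 (3R,4R)-4-isobutyl-5,7-dimethoxy-3-methylchroman-2-one
Product: 4 (3R,4S)-3-allyl-4-isobutyl-5,7-dimethoxy-3-methylchroman-2-one (methyl cis and allyl trans to isobutyl)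
Conditions: LiN(SiMe3)2, THF/DMPU, −78 °C; allyl bromide, −78 → −30 °C
Reagents that add atoms: allyl bromide, C=CCBr
Why: Second enolate alkylation in which the C-4 isobutyl group, held pseudoaxial by the peri 5-methoxy group, shields one face of the planar enolate so that allyl bromide enters trans to it and sets the quaternary centre.

Step 4
Reactants: 4 (3R,4S)-3-allyl-4-isobutyl-5,7-dimethoxy-3-methylchroman-2-one
Product: 6 (3R,4S)-3-allyl-4-isobutyl-5,7-dimethoxy-3-methylchroman-2-yl acetate (C-2 epimers), via aluminium lactolate 5 (not isolated)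
Conditions: i-Bu2AlH, CH2Cl2, −78 °C; then pyridine, DMAP, Ac2O, −78 → −20 °C
Reagents that add atoms: acetic anhydride, CC(=O)OC(C)=O
Why: Reductive acetylation of a lactone, in which the tetrahedral aluminium hemiacetal formed by half-reduction is acetylated in the flask before it can collapse, and both anomers of the acetate are equally useful.

Step 5
Reactants: 7 (+)-menthone
Product: 10 (2R,5S)-5-methyl-6-methylidene-2-(propan-2-yl)cyclohexan-1-one, via Mannich base 8 (not isolated), via trimethylammonium iodide 9 (not isolated)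
Conditions: LiN(i-Pr)2, THF, −78 °C; CH2=NMe2+ I−, −78 → 0 °C; MeI, MeOH, rt; aq. NaHCO3/CH2Cl2, rt; used at once
Reagents that add atoms: N,N-dimethylmethyleneiminium iodide (Eschenmoser's salt), C=[N+](C)C.[I-]
Why: Kinetic deprotonation at the CH2 α-carbon, Mannich reaction with the iminium salt, quaternisation and mild β-elimination of trimethylamine should give the α-methylene ketone without touching either existing stereocentre.

Step 6
Reactants: 6 (3R,4S)-3-allyl-4-isobutyl-5,7-dimethoxy-3-methylchroman-2-yl acetate; 10 (2R,5S)-5-methyl-6-methylidene-2-(propan-2-yl)cyclohexan-1-one (3 equiv)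
Product: 11 (3R,4S)-4-isobutyl-5,7-dimethoxy-3-methyl-3-{2-[(3R,6S)-6-methyl-2-oxo-3-(propan-2-yl)cyclohexylidene]ethyl}chroman-2-yl acetate (E/Z and C-2 mixtures)
Conditions: second-generation Hoveyda–Grubbs catalyst (5 mol %), CH2Cl2, 40 °C
Reagents that add atoms: none
Why: Olefin cross-metathesis between a terminal alkene and an excess of a 1,1-disubstituted enone alkene that does not homodimerise should give the trisubstituted enone, whose geometry is erased in step 7.

Step 7
Reactants: 11 (3R,4S)-4-isobutyl-5,7-dimethoxy-3-methyl-3-{2-[(3R,6S)-6-methyl-2-oxo-3-(propan-2-yl)cyclohexylidene]ethyl}chroman-2-yl acetate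
Product: 13 (1S,3R,3a'S,6S,9'R,9a'R)-9'-isobutyl-6',8'-dimethoxy-6,9a'-dimethyl-3-(propan-2-yl)-1',2',9',9a'-tetrahydro-3a'H-spiro[cyclohexane-1,3'-cyclopenta[b]chromen]-2-one, via triethylsilyl enol ether 12 (not isolated)
Conditions: RhCl(PPh3)3 (2 mol %), Et3SiH (1.1 equiv), toluene, 50 °C; evaporate to remove silane; Me3SiOTf (0.3 equiv), CH2Cl2, −78 → −40 °C
Reagents that add atoms: none
Why: RhCl(PPh3)3-catalysed 1,4-hydrosilylation puts hydride on the enone β-carbon and silicon on oxygen, so only the enol ether whose nucleophilic carbon is the ring carbon next to the methyl-bearing centre is formed; Me3SiOTf then ionises the exocyclic acetate to the 2-chromanyl oxocarbenium ion, which cannot lose a proton because C-3 is quaternary, and the enol ether carbon adds to it while the silyl group leaves as triethylsilyl acetate. The closest known reaction type is the intramolecular Mukaiyama aldol-type addition of a silyl enol ether to a cyclic oxocarbenium ion made from an anomeric acetate. Ring C closes in the 5-(enolexo)-exo-trig mode. The new O–CH centre (C-3a') is controlled by quaternary C-3 of the chroman: the two-carbon tether reaches only the oxocarbenium face it is attached to, so H-3a' ends cis to the angular methyl group. The spiro centre is controlled by the neighbouring methyl-bearing carbon of ring D: allylic strain with the tether holds that methyl group pseudoaxial and the oxocarbenium carbon enters anti to it, with the siloxy-bearing carbon on the ring-oxygen side. The step needs exocyclic rather than endocyclic ionisation (secured by the acetate, since ring opening would require an acyl oxocarbenium ion), carbon rather than oxygen attack (five- against seven-membered ring) and a single enol ether regioisomer (secured by the hydrosilylation), while both acetal anomers and both enone geometries converge on one product.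

Step 8
Reactants: 13 spiro ketone
Product: 14 (1S,3a'S,6S,9'R,9a'R)-9'-isobutyl-6',8'-dimethoxy-6,9a'-dimethyl-3-(propan-2-yl)-1',2',9',9a'-tetrahydro-3a'H-spiro[cyclohex-2-ene-1,3'-cyclopenta[b]chromen]-2-yl trifluoromethanesulfonate
Conditions: KN(SiMe3)2, THF, −78 → 0 °C; PhNTf2, 0 °C
Reagents that add atoms: N-phenylbis(trifluoromethanesulfonimide), O=S(=O)(N(c1ccccc1)S(=O)(=O)C(F)(F)F)C(F)(F)F
Why: Enolate O-sulfonylation in which the isopropyl-bearing carbon is the only enolisable position (the other α-carbon is the spiro centre), so a single enol triflate should form and the stray stereocentre is removed.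

Step 9
Reactants: 14 enol triflate
Product: 15 (1S,3a'S,6S,9'R,9a'R)-5',7'-diformyl-9'-isobutyl-6',8'-dimethoxy-6,9a'-dimethyl-3-(propan-2-yl)-1',2',9',9a'-tetrahydro-3a'H-spiro[cyclohex-2-ene-1,3'-cyclopenta[b]chromen]-2-yl trifluoromethanesulfonate
Conditions: Cl2CHOMe, TiCl4, CH2Cl2, −78 → 0 °C; H2O
Reagents that add atoms: dichloromethyl methyl ether, COC(Cl)Cl; water, O
Why: Rieche formylation should occur at both free positions of ring A, each flanked by two oxygen substituents, while the electron-poor enol triflate is inert to the Lewis acid, unlike the alkene it masks.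

Step 10
Reactants: 15 dialdehyde dimethyl ether
Product: 16 (1S,3a'S,6S,9'R,9a'R)-5',7'-diformyl-6',8'-dihydroxy-9'-isobutyl-6,9a'-dimethyl-3-(propan-2-yl)-1',2',9',9a'-tetrahydro-3a'H-spiro[cyclohex-2-ene-1,3'-cyclopenta[b]chromen]-2-yl trifluoromethanesulfonate
Conditions: BCl3, CH2Cl2, −78 → 0 °C; H2O
Reagents that add atoms: none
Why: Chelation-assisted ether cleavage, in which each methoxy group has an ortho formyl group to form a six-membered boron chelate, while the ring-B ether at a secondary carbon between two quaternary carbons should resist.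

Step 11
Reactants: 16 diphenol dialdehyde enol triflate
Product: 17 target, (1R,3a'S,6S,9'R,9a'R)-6',8'-dihydroxy-9'-isobutyl-6,9a'-dimethyl-3-(propan-2-yl)-1',2',9',9a'-tetrahydro-3a'H-spiro[cyclohex-2-ene-1,3'-cyclopenta[b]chromene]-5',7'-dicarbaldehyde
Conditions: Pd(OAc)2 (10 mol %), PPh3 (20 mol %), HCO2H, n-Bu3N, DMF, 60 °C
Reagents that add atoms: none
Why: Palladium-catalysed formate reduction of an enol triflate (oxidative addition to zerovalent palladium, hydride transfer from formate with loss of CO2, reductive elimination) should place the alkene exactly where the triflate sat and tolerate the phenols and aldehydes.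

**Compound list**

1 | 5,7-dimethoxycoumarin | COc1cc(OC)c2C=CC(=O)Oc2c1 | starting material
2 | (4R)-4-isobutyl-5,7-dimethoxychroman-2-one | CC(C)C[C@H]1c2c(OC)cc(OC)cc2OC(=O)C1 | intermediate
3 | (3R,4R)-4-isobutyl-5,7-dimethoxy-3-methylchroman-2-one (trans) | CC(C)C[C@H]1c2c(OC)cc(OC)cc2OC(=O)[C@@H]1C | intermediate
4 | (3R,4S)-3-allyl-4-isobutyl-5,7-dimethoxy-3-methylchroman-2-one | CC(C)C[C@H]1c2c(OC)cc(OC)cc2OC(=O)[C@]1(C)CC=C | intermediate
5 | diisobutylaluminium lactolate of 4 (C-2 epimers) | CC(C)C[C@H]1c2c(OC)cc(OC)cc2OC(O[Al](CC(C)C)CC(C)C)[C@]1(C)CC=C | intermediate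
6 | (3R,4S)-3-allyl-4-isobutyl-5,7-dimethoxy-3-methylchroman-2-yl acetate (C-2 epimers) | CC(C)C[C@H]1c2c(OC)cc(OC)cc2OC(OC(C)=O)[C@]1(C)CC=C | intermediate
7 | (+)-menthone, (2R,5S)-5-methyl-2-(propan-2-yl)cyclohexan-1-one | CC(C)[C@H]1CC[C@H](C)CC1=O | starting material
8 | 6-[(dimethylamino)methyl] derivative of 7 (aminomethyl trans to the 5-methyl group) | CN(C)C[C@H]1C(=O)[C@@H](C(C)C)CC[C@@H]1C | intermediate
9 | trimethylammonium iodide of 8 | C[N+](C)(C)C[C@H]1C(=O)[C@@H](C(C)C)CC[C@@H]1C.[I-] | intermediate
10 | (2R,5S)-5-methyl-6-methylidene-2-(propan-2-yl)cyclohexan-1-one | C=C1C(=O)[C@@H](C(C)C)CC[C@@H]1C | intermediate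
11 | (3R,4S)-4-isobutyl-5,7-dimethoxy-3-methyl-3-{2-[(3R,6S)-6-methyl-2-oxo-3-(propan-2-yl)cyclohexylidene]ethyl}chroman-2-yl acetate (E/Z and C-2 mixtures) | CC(C)C[C@H]1c2c(OC)cc(OC)cc2OC(OC(C)=O)[C@]1(C)CC=C1C(=O)[C@@H](C(C)C)CC[C@@H]1C | intermediate
12 | (3R,4S)-4-isobutyl-5,7-dimethoxy-3-methyl-3-{2-[(3R,6S)-6-methyl-3-(propan-2-yl)-2-(triethylsilyloxy)cyclohex-1-en-1-yl]ethyl}chroman-2-yl acetate (C-2 epimers) | CC(C)C[C@H]1c2c(OC)cc(OC)cc2OC(OC(C)=O)[C@]1(C)CCC1=C(O[Si](CC)(CC)CC)[C@@H](C(C)C)CC[C@@H]1C | intermediate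
13 | (1S,3R,3a'S,6S,9'R,9a'R)-9'-isobutyl-6',8'-dimethoxy-6,9a'-dimethyl-3-(propan-2-yl)-1',2',9',9a'-tetrahydro-3a'H-spiro[cyclohexane-1,3'-cyclopenta[b]chromen]-2-one | CC(C)C[C@H]1c2c(OC)cc(OC)cc2O[C@H]2[C@]1(C)CC[C@@]21C(=O)[C@@H](C(C)C)CC[C@@H]1C | intermediate
14 | enol triflate of 13, (1S,3a'S,6S,9'R,9a'R)-configured spiro[cyclohex-2-ene-1,3'-cyclopenta[b]chromen]-2-yl trifluoromethanesulfonate | CC(C)C[C@H]1c2c(OC)cc(OC)cc2O[C@H]2[C@]1(C)CC[C@@]21C(OS(=O)(=O)C(F)(F)F)=C(C(C)C)CC[C@@H]1C | intermediate
15 | 5',7'-diformyl-6',8'-dimethoxy enol triflate | CC(C)C[C@H]1c2c(OC)c(C=O)c(OC)c(C=O)c2O[C@H]2[C@]1(C)CC[C@@]21C(OS(=O)(=O)C(F)(F)F)=C(C(C)C)CC[C@@H]1C | intermediate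
16 | 5',7'-diformyl-6',8'-dihydroxy enol triflate | CC(C)C[C@H]1c2c(O)c(C=O)c(O)c(C=O)c2O[C@H]2[C@]1(C)CC[C@@]21C(OS(=O)(=O)C(F)(F)F)=C(C(C)C)CC[C@@H]1C | intermediate
17 | (1R,3a'S,6S,9'R,9a'R)-6',8'-dihydroxy-9'-isobutyl-6,9a'-dimethyl-3-(propan-2-yl)-1',2',9',9a'-tetrahydro-3a'H-spiro[cyclohex-2-ene-1,3'-cyclopenta[b]chromene]-5',7'-dicarbaldehyde | CC(C)C[C@H]1c2c(O)c(C=O)c(O)c(C=O)c2O[C@H]2[C@]1(C)CC[C@@]21C=C(C(C)C)CC[C@@H]1C | target

**Step count**

Total: 11 steps. Longest linear sequence: 10 steps (steps 1–4 and 6–11); step 5 is the side branch.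

**Steps most likely to fail**

1. Step 6. The doubly α-branched 1,1-disubstituted alkene of 10 may never load onto ruthenium, so that 6 only homodimerises while 10 slowly isomerises to the endocyclic enone. The fallback replaces metathesis by carbonyl chemistry. It sets out from 6, whose allyl group would be cleaved (OsO4 cat., NaIO4, 2,6-lutidine, dioxane/H2O) to the aldehyde (3R,4S)-4-isobutyl-5,7-dimethoxy-3-methyl-3-(2-oxoethyl)chroman-2-yl acetate F1. Aldol addition of the kinetic lithium enolate of 7 (LiN(i-Pr)2, THF, −78 °C) should give the β-hydroxy ketone F2. Mesylation (MsCl, Et3N, 0 °C) to the mesylate F3 and elimination with DBU would come back to the route at 11.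

2. Step 7. Carbon–carbon bond formation at the tetrasubstituted enol ether carbon may be slower than capture of the oxocarbenium ion by traces of silane, or the trans-disposed isopropyl group may erode facial selectivity at the spiro carbon. The fallback generates the nucleophile without any hydride source and under equilibrating conditions. It sets out from 11, which would be hydrogenated (H2, Pd/C, EtOAc) to the saturated keto acetate F4, a mixture at the new α-carbon. Me3SiOTf and i-Pr2NEt in CH2Cl2 (−78 → 0 °C) should then form silyl enol ethers reversibly. Only the trimethylsilyl enol ether toward the chain-bearing carbon F5 can close a five-membered ring, so both α-epimers and both isopropyl epimers should funnel into the spiro ketone, coming back at 13.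

3. Step 1. The peri 5-methoxy group may slow the catalysed addition enough for the unselective background addition of the Grignard reagent to erode enantiomeric purity. The fallback swaps the copper–Grignard system for a rhodium–alkenyl nucleophile. From 1, rhodium-catalysed asymmetric 1,4-addition of 2-methylprop-1-enylboronic acid (Rh(acac)(C2H4)2, BINAP antipode as required, dioxane/H2O, 60 °C) should give (4S)-5,7-dimethoxy-4-(2-methylprop-1-en-1-yl)chroman-2-one F6. Hydrogenation of F6 (H2, Pd/C, EtOAc) comes back to the route at 2.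

**Further compounds**

F1 | step 6 | (3R,4S)-4-isobutyl-5,7-dimethoxy-3-methyl-3-(2-oxoethyl)chroman-2-yl acetate (C-2 epimers) | CC(C)C[C@H]1c2c(OC)cc(OC)cc2OC(OC(C)=O)[C@]1(C)CC=O
F2 | step 6 | (3R,4S)-3-{2-hydroxy-2-[(3R,6S)-6-methyl-2-oxo-3-(propan-2-yl)cyclohexyl]ethyl}-4-isobutyl-5,7-dimethoxy-3-methylchroman-2-yl acetate (mixture at the carbinol and ring α-carbons) | CC(C)C[C@H]1c2c(OC)cc(OC)cc2OC(OC(C)=O)[C@]1(C)CC(O)C1C(=O)[C@@H](C(C)C)CC[C@@H]1C
F3 | step 6 | methanesulfonate of F2 | CC(C)C[C@H]1c2c(OC)cc(OC)cc2OC(OC(C)=O)[C@]1(C)CC(OS(C)(=O)=O)C1C(=O)[C@@H](C(C)C)CC[C@@H]1C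
F4 | step 7 | (3R,4S)-4-isobutyl-5,7-dimethoxy-3-methyl-3-{2-[(3R,6S)-6-methyl-2-oxo-3-(propan-2-yl)cyclohexyl]ethyl}chroman-2-yl acetate (mixture at the ring α-carbon) | CC(C)C[C@H]1c2c(OC)cc(OC)cc2OC(OC(C)=O)[C@]1(C)CCC1C(=O)[C@@H](C(C)C)CC[C@@H]1C
F5 | step 7 | trimethylsilyl analogue of 12 (isopropyl-bearing carbon equilibrating) | CC(C)C[C@H]1c2c(OC)cc(OC)cc2OC(OC(C)=O)[C@]1(C)CCC1=C(O[Si](C)(C)C)C(C(C)C)CC[C@@H]1C
F6 | step 1 | (4S)-5,7-dimethoxy-4-(2-methylprop-1-en-1-yl)chroman-2-one | CC(C)=C[C@H]1c2c(OC)cc(OC)cc2OC(=O)C1
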